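**Plan**

- Retrosynthetic cuts, in order: the enone Cα=Cβ bond (aldol condensation); the aryl–acetyl bond; the aryl–C4 bond of the oxane (coupling at a C4 enol triflate, then C=C saturation); O1–C6 (oxa-Michael); last, C3–C4 and C4–C5 in one operation.
- Enabling feature: in the oxane ring (O1, C2, C3, C4, C5, C6), C4 lies between the methylenes C3 and C5, and each of these is bonded to an oxygen-bearing carbon (C2, C6). This is the pattern left when a carbonyl-anion equivalent at C4 opens two terminal epoxides.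
- Forward: two epoxides are prepared and stitched through a 2-silyl-1,3-dithiane into the open C1–C7 chain (no ring). Ketone unmasking and acid then close the only new ring, the 2,6-cis oxan-4-one. Triflation, Suzuki coupling, hydrogenation, MOM protection, ortho-lithiation/acetylation, Claisen–Schmidt condensation and deprotection follow.
- Stereochemistry: C2 comes from (S)-epichlorohydrin and its C–O bond is never broken. C6 is set cis to C2 under thermodynamic control in the ring closure. C4 is set by hydrogen delivery to the face anti to the C2/C6 substituents. The enone is E by thermodynamic control.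

Key step: step 4

Remark (assumptions): ring positions are O1, C2 (carries the arylethyl chain), C3, C4 (carries the chalcone aryl), C5, C6 (carries the 4-oxyphenyl group). (S)-Epichlorohydrin is taken from the chiral pool, so no resolution is needed. The two double-bond isomers from step 7 are carried as a mixture because both give the same product in step 11.

**Route**

Step 1
Reactants: 1 4-(benzyloxy)benzyl chloride; 2 (S)-epichlorohydrin
Product: 4 (2S)-4-[4-(benzyloxy)phenyl]-1-chlorobutan-2-ol, via 4-(benzyloxy)benzylmagnesium chloride 3 (not isolated)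
Conditions: Mg, Et2O/THF, 0 °C→rt (slow addition); CuI (10 mol%), 2, −40→−20 °C; 1 M HCl
Reagents that add atoms: none
Why: Copper-catalysed Grignard opening of an epoxide occurs by SN2 at the unsubstituted CH2 of epichlorohydrin and outruns chloride displacement at low temperature; the C–O bond of the stereocentre is untouched, so (S) is carried into 4.

Step 2
Reactants: 4 (2S)-4-[4-(benzyloxy)phenyl]-1-chlorobutan-2-ol
Product: 5 (2S)-2-{2-[4-(benzyloxy)phenyl]ethyl}oxirane
Conditions: powdered NaOH, Et2O, rt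
Reagents that add atoms: none
Why: Intramolecular Williamson etherification (3-exo-tet) of the chlorohydrin alkoxide displaces the primary chloride without touching the stereogenic C–O bond, so 5 should be the (S)-epoxide.

Step 3
Reactants: 6 4-(benzyloxy)benzaldehyde
Product: 7 2-[4-(benzyloxy)phenyl]oxirane (racemic)
Conditions: Me3S+ I−, NaH, DMSO/THF, 0 °C→rt; product used after filtration through base-washed silica
Reagents that add atoms: trimethylsulfonium iodide, C[S+](C)C.[I-]
Why: Corey–Chaykovsky epoxidation (ylide addition, betaine closure); the new centre is deliberately left racemic because it becomes C6, which is re-set in step 6.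

Step 4
Reactants: 8 2-(tert-butyldimethylsilyl)-1,3-dithiane; 5 (2S)-2-{2-[4-(benzyloxy)phenyl]ethyl}oxirane; 7 2-[4-(benzyloxy)phenyl]oxirane
Product: 12 1-[4-(benzyloxy)phenyl]-2-(2-{(2S)-4-[4-(benzyloxy)phenyl]-2-[(tert-butyldimethylsilyl)oxy]butyl}-1,3-dithian-2-yl)ethan-1-ol (both carbinol epimers), via lithiated silyl dithiane 9 (not isolated), via C-silyl lithium alkoxide 10 (not isolated), via O-silyl dithianyllithium 11 (not isolated)
Conditions: t-BuLi, Et2O, −78→−45 °C; 5, Et2O, −78→−25 °C; then 7, HMPA/THF, −78→0 °C; aq NH4Cl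
Reagents that add atoms: none
Why: Lithiated dithiane 9 opens 5 by SN2 at its CH2 terminus in ether, where alkoxide 10 is a tight lithium aggregate and the silyl group stays on carbon; adding HMPA/THF with 7 loosens the ion pair, silicon migrates from C to O (1,4-Brook rearrangement) and the new anion 11 attacks the CH2 terminus of 7, so C3–C4 and C4–C5 are both formed in one flask. The closest known reaction type is the solvent-gated multicomponent anion relay coupling of 2-silyl-1,3-dithianes with two different terminal epoxides. No ring is closed; the step joins an open chain. No stereocentre of the target is created: the (S) centre of 5 is a spectator because its C–O bond is not broken, and the carbinol carbon from racemic 7 forms as both epimers, which converge in step 6. The step needs cross-coupling instead of double addition of one epoxide, and terminal opening of both epoxides; the first is secured by the order of addition and by withholding the polar cosolvent until 5 is consumed. The second follows from the steric bias of monosubstituted epoxides, helped for the aryl epoxide by HMPA, which strips lithium from the epoxide oxygen and so disfavours benzylic opening or rearrangement; silicon ends on the non-benzylic oxygen and leaves the benzylic hydroxyl free for step 6.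

Step 5
Reactants: 12 the dithiane from step 4
Product: 13 (5S)-1,7-bis[4-(benzyloxy)phenyl]-5-[(tert-butyldimethylsilyl)oxy]-1-hydroxyheptan-3-one (both C1 epimers)
Conditions: MeI (excess), CaCO3, MeCN/H2O (9:1), 45 °C
Reagents that add atoms: water, O
Why: Alkylative dithiane hydrolysis: S-methylation makes a sulfonium leaving group and water delivers the carbonyl oxygen under buffered, near-neutral conditions that a silyl ether, a benzylic alcohol and benzyl ethers should tolerate.

Step 6
Reactants: 13 (5S)-1,7-bis[4-(benzyloxy)phenyl]-5-[(tert-butyldimethylsilyl)oxy]-1-hydroxyheptan-3-one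
Product: 16 (2S,6S)-6-[4-(benzyloxy)phenyl]-2-{2-[4-(benzyloxy)phenyl]ethyl}oxan-4-one (2,6-cis), via dihydroxy ketone 14 (not isolated), via hydroxy enone 15 (not isolated)
Conditions: p-TsOH·H2O, MeCN/H2O (20:1), rt→45 °C
Reagents that add atoms: none
Why: Acid cleaves the silyl ether, the p-alkoxybenzylic β-hydroxy ketone loses water (E1-type aldol dehydration) to the (E)-enone 15, and a reversible 6-endo-trig oxa-Michael addition of the C2 hydroxyl closes the ring; under this thermodynamic control both substituents should sit equatorial, so C6 is set cis to the untouched (S)-C2 and both epimers of 13 converge.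

Step 7
Reactants: 16 (2S,6S)-6-[4-(benzyloxy)phenyl]-2-{2-[4-(benzyloxy)phenyl]ethyl}oxan-4-one
Product: 17 (2S,6S)-6-[4-(benzyloxy)phenyl]-2-{2-[4-(benzyloxy)phenyl]ethyl}-5,6-dihydro-2H-pyran-4-yl trifluoromethanesulfonate (C3=C4 isomer) and 18 (2S,6S)-6-[4-(benzyloxy)phenyl]-2-{2-[4-(benzyloxy)phenyl]ethyl}-3,6-dihydro-2H-pyran-4-yl trifluoromethanesulfonate (C4=C5 isomer)
Conditions: KHMDS, THF, −78 °C; PhNTf2, −78→0 °C; aq NH4Cl
Reagents that add atoms: N-phenylbis(trifluoromethanesulfonimide), O=S(=O)(N(c1ccccc1)S(=O)(=O)C(F)(F)F)C(F)(F)F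
Why: Kinetic enolisation and O-sulfonylation (enol triflate formation) at low temperature; the ring C–O bonds lie close to the nodal plane of the cyclic enolate, which holds back β-elimination, and the two regioisomers are equivalent for the steps that follow.

Step 8
Reactants: 19 5-methoxyresorcinol
Product: 20 1-methoxy-3,5-bis(methoxymethoxy)benzene
Conditions: NaH, MOMCl, DMF, 0 °C→rt
Reagents that add atoms: chloromethyl methyl ether, COCCl
Why: Williamson-type O-alkylation of the two phenoxides installs acetal protecting groups that are also strong ortho-directing groups.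

Step 9
Reactants: 20 1-methoxy-3,5-bis(methoxymethoxy)benzene
Product: 22 2-[4-methoxy-2,6-bis(methoxymethoxy)phenyl]-4,4,5,5-tetramethyl-1,3,2-dioxaborolane, via aryllithium 21 (not isolated)
Conditions: n-BuLi, THF, 0 °C; i-PrOBpin, −78 °C→rt; aq NH4Cl
Reagents that add atoms: 2-isopropoxy-4,4,5,5-tetramethyl-1,3,2-dioxaborolane, CC(C)OB1OC(C)(C)C(C)(C)O1
Why: Directed ortho-metalation at the position between the two chelating MOM ethers, the kinetically most acidic site, followed by borylation of the aryllithium with the borate ester.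

Step 10
Reactants: 17 and 18 enol triflates (mixture); 22 the aryl pinacol boronate
Product: 23 (2S,6S)-6-[4-(benzyloxy)phenyl]-2-{2-[4-(benzyloxy)phenyl]ethyl}-4-[4-methoxy-2,6-bis(methoxymethoxy)phenyl]-5,6-dihydro-2H-pyran (C3=C4 isomer) and 24 (2S,6S)-6-[4-(benzyloxy)phenyl]-2-{2-[4-(benzyloxy)phenyl]ethyl}-4-[4-methoxy-2,6-bis(methoxymethoxy)phenyl]-3,6-dihydro-2H-pyran (C4=C5 isomer)
Conditions: Pd(OAc)2 (5 mol%), SPhos (10 mol%), K3PO4, THF/H2O (10:1), 60 °C
Reagents that add atoms: none
Why: Suzuki–Miyaura coupling of an alkenyl triflate; a bulky electron-rich biarylphosphine is the established answer to di-ortho-alkoxy arylboron partners, whose transmetalation must outrun protodeboronation, and C2/C6 are spectators.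

Step 11
Reactants: 23 and 24 aryl dihydropyrans (mixture)
Product: 25 (2S,4R,6S)-6-(4-hydroxyphenyl)-2-[2-(4-hydroxyphenyl)ethyl]-4-[4-methoxy-2,6-bis(methoxymethoxy)phenyl]oxane (all-cis)
Conditions: H2 (1–4 atm), 10% Pd/C, EtOAc/MeOH, rt
Reagents that add atoms: none
Why: Heterogeneous hydrogenation should deliver hydrogen to the ring face anti to the C2 and C6 substituents (the face carrying C2–H and C6–H), placing the aryl group cis to both and setting C4 as R in the all-equatorial isomer; the same conditions hydrogenolyse the two benzyl ethers, and both alkene isomers converge.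

Step 12
Reactants: 25 the all-cis diphenol
Product: 26 (2S,4R,6S)-4-[4-methoxy-2,6-bis(methoxymethoxy)phenyl]-6-[4-(methoxymethoxy)phenyl]-2-{2-[4-(methoxymethoxy)phenyl]ethyl}oxane
Conditions: NaH, MOMCl, DMF, 0 °C→rt
Reagents that add atoms: chloromethyl methyl ether, COCCl
Why: Phenoxide O-alkylation; masking both phenols as MOM ethers makes the substrate compatible with organolithium and hydroxide and lets all five acetals fall in one final operation.

Step 13
Reactants: 26 the tetra-MOM ether
Product: 28 1-{6-methoxy-2,4-bis(methoxymethoxy)-3-[(2S,4R,6S)-6-[4-(methoxymethoxy)phenyl]-2-{2-[4-(methoxymethoxy)phenyl]ethyl}oxan-4-yl]phenyl}ethan-1-one, via aryllithium 27 (not isolated)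
Conditions: n-BuLi, TMEDA, THF, −20→0 °C; MeC(O)N(OMe)Me, −78→0 °C; aq NH4Cl
Reagents that add atoms: N-methoxy-N-methylacetamide, CC(=O)N(C)OC
Why: Directed ortho-metalation at the only type of ring position flanked by two alkoxy directing groups (OMOM and OMe; the two such positions are equivalent by symmetry), then acylation with a Weinreb amide, whose chelated adduct stops at the ketone.

Step 14
Reactants: 28 the aryl methyl ketone; 29 4-(methoxymethoxy)benzaldehyde
Product: 30 (2E)-1-{6-methoxy-2,4-bis(methoxymethoxy)-3-[(2S,4R,6S)-6-[4-(methoxymethoxy)phenyl]-2-{2-[4-(methoxymethoxy)phenyl]ethyl}oxan-4-yl]phenyl}-3-[4-(methoxymethoxy)phenyl]prop-2-en-1-one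
Conditions: KOH, EtOH/H2O, rt→40 °C
Reagents that add atoms: none
Why: Claisen–Schmidt condensation of a methyl ketone enolate with a non-enolisable aldehyde; E1cB dehydration should give the more stable (E)-enone, and MOM ethers and the oxane are inert to hydroxide.

Step 15
Reactants: 30 the penta-MOM chalcone
Product: 31 (2E)-1-{2,4-dihydroxy-3-[(2S,4R,6S)-6-(4-hydroxyphenyl)-2-[2-(4-hydroxyphenyl)ethyl]oxan-4-yl]-6-methoxyphenyl}-3-(4-hydroxyphenyl)prop-2-en-1-one (CNP0215517.1)
Conditions: HCl (ca. 1 M) in MeOH/THF, rt, stopped on full conversion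
Reagents that add atoms: none
Why: Acid-catalysed acetal cleavage of the five MOM ethers, with the methyl ether untouched; the all-equatorial ring is the thermodynamic isomer, so any reversible ionisation at the benzylic C6–O bond cannot change it, and brief reaction at room temperature should keep the 2'-hydroxychalcone from closing to a flavanone.

**Compound list**

1 | 4-(benzyloxy)benzyl chloride | ClCc1ccc(OCc2ccccc2)cc1 | starting material
2 | (S)-epichlorohydrin | ClC[C@@H]1CO1 | starting material
3 | 4-(benzyloxy)benzylmagnesium chloride (formed in the flask, step 1) | Cl[Mg]Cc1ccc(OCc2ccccc2)cc1 | intermediate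
4 | (2S)-4-[4-(benzyloxy)phenyl]-1-chlorobutan-2-ol | ClC[C@@H](O)CCc1ccc(OCc2ccccc2)cc1 | intermediate
5 | (2S)-2-{2-[4-(benzyloxy)phenyl]ethyl}oxirane | C1O[C@H]1CCc1ccc(OCc2ccccc2)cc1 | intermediate
6 | 4-(benzyloxy)benzaldehyde | O=Cc1ccc(OCc2ccccc2)cc1 | starting material
7 | 2-[4-(benzyloxy)phenyl]oxirane (racemic) | C1OC1c1ccc(OCc2ccccc2)cc1 | intermediate
8 | 2-(tert-butyldimethylsilyl)-1,3-dithiane | CC(C)(C)[Si](C)(C)C1SCCCS1 | starting material
9 | 2-lithio-2-(tert-butyldimethylsilyl)-1,3-dithiane (formed in the flask, step 4) | [Li]C1([Si](C)(C)C(C)(C)C)SCCCS1 | intermediate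
10 | lithium (2S)-4-[4-(benzyloxy)phenyl]-1-[2-(tert-butyldimethylsilyl)-1,3-dithian-2-yl]butan-2-olate (formed in the flask, step 4) | [Li]O[C@@H](CCc1ccc(OCc2ccccc2)cc1)CC1([Si](C)(C)C(C)(C)C)SCCCS1 | intermediate
11 | 2-lithio-2-{(2S)-4-[4-(benzyloxy)phenyl]-2-[(tert-butyldimethylsilyl)oxy]butyl}-1,3-dithiane (formed in the flask, step 4) | CC(C)(C)[Si](C)(C)O[C@@H](CCc1ccc(OCc2ccccc2)cc1)CC1([Li])SCCCS1 | intermediate
12 | 1-[4-(benzyloxy)phenyl]-2-(2-{(2S)-4-[4-(benzyloxy)phenyl]-2-[(tert-butyldimethylsilyl)oxy]butyl}-1,3-dithian-2-yl)ethan-1-ol (both carbinol epimers) | CC(C)(C)[Si](C)(C)O[C@@H](CCc1ccc(OCc2ccccc2)cc1)CC1(CC(O)c2ccc(OCc3ccccc3)cc2)SCCCS1 | intermediate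
13 | (5S)-1,7-bis[4-(benzyloxy)phenyl]-5-[(tert-butyldimethylsilyl)oxy]-1-hydroxyheptan-3-one (both C1 epimers) | CC(C)(C)[Si](C)(C)O[C@@H](CCc1ccc(OCc2ccccc2)cc1)CC(=O)CC(O)c1ccc(OCc2ccccc2)cc1 | intermediate
14 | (5S)-1,7-bis[4-(benzyloxy)phenyl]-1,5-dihydroxyheptan-3-one (formed in the flask, step 6) | O[C@@H](CCc1ccc(OCc2ccccc2)cc1)CC(=O)CC(O)c1ccc(OCc2ccccc2)cc1 | intermediate
15 | (1E,5S)-1,7-bis[4-(benzyloxy)phenyl]-5-hydroxyhept-1-en-3-one (formed in the flask, step 6) | O[C@@H](CCc1ccc(OCc2ccccc2)cc1)CC(=O)/C=C/c1ccc(OCc2ccccc2)cc1 | intermediate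
16 | (2S,6S)-6-[4-(benzyloxy)phenyl]-2-{2-[4-(benzyloxy)phenyl]ethyl}oxan-4-one | O=C1C[C@H](CCc2ccc(OCc3ccccc3)cc2)O[C@H](c2ccc(OCc3ccccc3)cc2)C1 | intermediate
17 | (2S,6S)-6-[4-(benzyloxy)phenyl]-2-{2-[4-(benzyloxy)phenyl]ethyl}-5,6-dihydro-2H-pyran-4-yl trifluoromethanesulfonate | O=S(=O)(OC1=C[C@H](CCc2ccc(OCc3ccccc3)cc2)O[C@H](c2ccc(OCc3ccccc3)cc2)C1)C(F)(F)F | intermediate
18 | (2S,6S)-6-[4-(benzyloxy)phenyl]-2-{2-[4-(benzyloxy)phenyl]ethyl}-3,6-dihydro-2H-pyran-4-yl trifluoromethanesulfonate | O=S(=O)(OC1=C[C@@H](c2ccc(OCc3ccccc3)cc2)O[C@@H](CCc2ccc(OCc3ccccc3)cc2)C1)C(F)(F)F | intermediate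
19 | 5-methoxyresorcinol | COc1cc(O)cc(O)c1 | starting material
20 | 1-methoxy-3,5-bis(methoxymethoxy)benzene | COCOc1cc(OC)cc(OCOC)c1 | intermediate
21 | [4-methoxy-2,6-bis(methoxymethoxy)phenyl]lithium (formed in the flask, step 9) | COCOc1cc(OC)cc(OCOC)c1[Li] | intermediate
22 | 2-[4-methoxy-2,6-bis(methoxymethoxy)phenyl]-4,4,5,5-tetramethyl-1,3,2-dioxaborolane | COCOc1cc(OC)cc(OCOC)c1B1OC(C)(C)C(C)(C)O1 | intermediate
23 | (2S,6S)-6-[4-(benzyloxy)phenyl]-2-{2-[4-(benzyloxy)phenyl]ethyl}-4-[4-methoxy-2,6-bis(methoxymethoxy)phenyl]-5,6-dihydro-2H-pyran | COCOc1cc(OC)cc(OCOC)c1C4=C[C@H](CCc2ccc(OCc3ccccc3)cc2)O[C@H](c2ccc(OCc3ccccc3)cc2)C4 | intermediate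
24 | (2S,6S)-6-[4-(benzyloxy)phenyl]-2-{2-[4-(benzyloxy)phenyl]ethyl}-4-[4-methoxy-2,6-bis(methoxymethoxy)phenyl]-3,6-dihydro-2H-pyran | COCOc1cc(OC)cc(OCOC)c1C4=C[C@@H](c2ccc(OCc3ccccc3)cc2)O[C@@H](CCc2ccc(OCc3ccccc3)cc2)C4 | intermediate
25 | (2S,4R,6S)-6-(4-hydroxyphenyl)-2-[2-(4-hydroxyphenyl)ethyl]-4-[4-methoxy-2,6-bis(methoxymethoxy)phenyl]oxane | COCOc1cc(OC)cc(OCOC)c1[C@@H]2C[C@H](CCc3ccc(O)cc3)O[C@H](c3ccc(O)cc3)C2 | intermediate
26 | (2S,4R,6S)-4-[4-methoxy-2,6-bis(methoxymethoxy)phenyl]-6-[4-(methoxymethoxy)phenyl]-2-{2-[4-(methoxymethoxy)phenyl]ethyl}oxane | COCOc1cc(OC)cc(OCOC)c1[C@@H]2C[C@H](CCc3ccc(OCOC)cc3)O[C@H](c3ccc(OCOC)cc3)C2 | intermediate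
27 | {6-methoxy-2,4-bis(methoxymethoxy)-3-[(2S,4R,6S)-6-[4-(methoxymethoxy)phenyl]-2-{2-[4-(methoxymethoxy)phenyl]ethyl}oxan-4-yl]phenyl}lithium (formed in the flask, step 13) | COCOc1c([Li])c(OC)cc(OCOC)c1[C@@H]2C[C@H](CCc3ccc(OCOC)cc3)O[C@H](c3ccc(OCOC)cc3)C2 | intermediate
28 | 1-{6-methoxy-2,4-bis(methoxymethoxy)-3-[(2S,4R,6S)-6-[4-(methoxymethoxy)phenyl]-2-{2-[4-(methoxymethoxy)phenyl]ethyl}oxan-4-yl]phenyl}ethan-1-one | COCOc1c(C(C)=O)c(OC)cc(OCOC)c1[C@@H]2C[C@H](CCc3ccc(OCOC)cc3)O[C@H](c3ccc(OCOC)cc3)C2 | intermediate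
29 | 4-(methoxymethoxy)benzaldehyde | COCOc1ccc(C=O)cc1 | starting material
30 | (2E)-1-{6-methoxy-2,4-bis(methoxymethoxy)-3-[(2S,4R,6S)-6-[4-(methoxymethoxy)phenyl]-2-{2-[4-(methoxymethoxy)phenyl]ethyl}oxan-4-yl]phenyl}-3-[4-(methoxymethoxy)phenyl]prop-2-en-1-one | COCOc1c(C(=O)/C=C/c4ccc(OCOC)cc4)c(OC)cc(OCOC)c1[C@@H]2C[C@H](CCc3ccc(OCOC)cc3)O[C@H](c3ccc(OCOC)cc3)C2 | intermediate
31 | (2E)-1-{2,4-dihydroxy-3-[(2S,4R,6S)-6-(4-hydroxyphenyl)-2-[2-(4-hydroxyphenyl)ethyl]oxan-4-yl]-6-methoxyphenyl}-3-(4-hydroxyphenyl)prop-2-en-1-one | COc1cc(O)c([C@@H]2C[C@H](CCc3ccc(O)cc3)O[C@H](c3ccc(O)cc3)C2)c(O)c1C(=O)/C=C/c1ccc(O)cc1 | target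

**Totals**

Total step count: 15. Longest linear sequence: 12 steps (1, 2, 4, 5, 6, 7, 10, 11, 12, 13, 14, 15, from 4-(benzyloxy)benzyl chloride).

**Steps most likely to fail**

Step 4. The relay anion may attack the benzylic carbon of the electron-rich aryl epoxide, or that epoxide may rearrange under lithium catalysis to the arylacetaldehyde before it is opened. Either way the second C–C bond would form with poor regiocontrol or not at all. The fallback sets out from 8 and 5 and returns to the route at 13. The first half of the relay is run unchanged, but anion 11 is trapped with iodomethane in HMPA/THF instead of with 7, which should give tert-butyl{[(2S)-4-[4-(benzyloxy)phenyl]-1-(2-methyl-1,3-dithian-2-yl)butan-2-yl]oxy}dimethylsilane F1. Alkylative hydrolysis (MeI, CaCO3, aqueous MeCN) should then give the methyl ketone (4S)-6-[4-(benzyloxy)phenyl]-4-[(tert-butyldimethylsilyl)oxy]hexan-2-one F2. Its kinetic boron enolate on the methyl side (dicyclohexylboron chloride, Et3N, Et2O, −78 °C) is added to aldehyde 6 in an aldol addition with oxidative work-up, which delivers 13 as either C1 epimer. C5 then comes from iodomethane and the C5–C6 bond from the aldol step, so the robust aldehyde replaces the fragile epoxide.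

Step 11. Hydrogen delivery to the hindered trisubstituted double bond next to a di-ortho-substituted arene may show poor facial selectivity. Slow reduction may let palladium walk the double bond toward the oxygen-bearing C2 or C6 and erase a stereocentre. The C6–O bond, allylic as well as benzylic in isomer 24, may be hydrogenolysed with ring opening. The fallback sets out from the mixture 23/24 and returns at 25. A metal-hydride hydrogen-atom-transfer hydrogenation (Mn(dpm)3 cat., PhSiH3, t-BuOOH, i-PrOH, rt) adds a hydrogen atom to the unsubstituted alkene carbon. The planar tertiary benzylic C4 radical then accepts the second hydrogen under product-stability control. This should give the all-equatorial (2S,4R,6S)-6-[4-(benzyloxy)phenyl]-2-{2-[4-(benzyloxy)phenyl]ethyl}-4-[4-methoxy-2,6-bis(methoxymethoxy)phenyl]oxane F3 with the benzyl ethers and ring C–O bonds intact. Ordinary hydrogenolysis of the two benzyl ethers (H2, Pd/C, EtOAc), with no allylic C–O bond left in the molecule, then gives 25.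

Step 13. Metalation may occur at the wrong site: ortho to the single MOM ether on either remote aryl ring, or at the benzylic, oxygen-bearing C6–H, which would lead to ring opening or Wittig-type rearrangement. Metalation of the crowded ring may also be incomplete. The fallback sets out from 26 and returns at 27 and thereby 28. Electrophilic bromination (NBS, MeCN, 0 °C) should select the free position of the most electron-rich, 1,3,5-trioxygenated ring (the two free positions are equivalent). This gives (2S,4R,6S)-4-[3-bromo-4-methoxy-2,6-bis(methoxymethoxy)phenyl]-6-[4-(methoxymethoxy)phenyl]-2-{2-[4-(methoxymethoxy)phenyl]ethyl}oxane F4. Bromine–lithium exchange (n-BuLi, THF, −78 °C), far faster than any deprotonation, generates the same aryllithium 27. This is acylated with N-methoxy-N-methylacetamide as in the main route to give 28.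

Further compounds
F1 | step 4 | tert-butyl{[(2S)-4-[4-(benzyloxy)phenyl]-1-(2-methyl-1,3-dithian-2-yl)butan-2-yl]oxy}dimethylsilane | CC(C)(C)[Si](C)(C)O[C@@H](CCc1ccc(OCc2ccccc2)cc1)CC1(C)SCCCS1
F2 | step 4 | (4S)-6-[4-(benzyloxy)phenyl]-4-[(tert-butyldimethylsilyl)oxy]hexan-2-one | CC(C)(C)[Si](C)(C)O[C@@H](CCc1ccc(OCc2ccccc2)cc1)CC(C)=O
F3 | step 11 | (2S,4R,6S)-6-[4-(benzyloxy)phenyl]-2-{2-[4-(benzyloxy)phenyl]ethyl}-4-[4-methoxy-2,6-bis(methoxymethoxy)phenyl]oxane | COCOc1cc(OC)cc(OCOC)c1[C@@H]2C[C@H](CCc3ccc(OCc4ccccc4)cc3)O[C@H](c3ccc(OCc4ccccc4)cc3)C2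
F4 | step 13 | (2S,4R,6S)-4-[3-bromo-4-methoxy-2,6-bis(methoxymethoxy)phenyl]-6-[4-(methoxymethoxy)phenyl]-2-{2-[4-(methoxymethoxy)phenyl]ethyl}oxane | COCOc1c(Br)c(OC)cc(OCOC)c1[C@@H]2C[C@H](CCc3ccc(OCOC)cc3)O[C@H](c3ccc(OCOC)cc3)C2
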